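**Plan**

Ring labels: A is the para-disubstituted ring, B the 1,2,3-trisubstituted phenol ring, C the meta-disubstituted ring and D the 1,2,4-trisubstituted phenol ring (C-1 OH, C-2 O–ring A, C-4 bridge). The macrocycle has 18 ring atoms.
Cuts, in retrosynthetic order: the two O–CH3 bonds of the dimethyl ether; the bond from ring D C-4 to the adjacent CH2 of the C/D bridge; the central C–C bond of the A/B bridge; the ring A C–O(D) and ring B C–O(C) aryl ether bonds.
Key event: a cathodic, nickel-catalysed decarboxylative radical arylation. The bridge CH2 is carried as an acid one carbon longer (N-hydroxyphthalimide ester) and ring D C-4 as an iodide. Both helpers leave during the ring closure (CO2, phthalimide, iodide), so the saturated bridge forms directly.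
Enabling feature: ring D C-4 lies para to OMe, so simple iodination finds it. The bridge carbon is an unbranched 2-(ring C)ethyl position whose radical has no reachable 1,5-hydrogen and only a degenerate 1,2-aryl shift. The ortho-linked ring B and the meta-linked rings C and D fold the open chain so that its ends can meet.
Forward order: the D–O–A aldehyde and the C–O–B phosphonium salt come from two SNAr reactions, the chain is joined by Wittig olefination and diimide reduction, the 18-membered ring is closed, and the methyl ethers are removed.
Stereochemistry: the target has no stereocentre, and the alkene geometry of the Wittig product is erased by the reduction.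

Key step: step 10

Assumption: the 18-membered ring is taken to be conformationally mobile at room temperature, so no planar or axial chirality has to be controlled.

Step 1
Reactants: 1 guaiacol (2-methoxyphenol); 2 4-fluorobenzaldehyde
Product: 3 4-(2-methoxyphenoxy)benzaldehyde
Conditions: K2CO3, DMF, 130 °C
Reagents that add atoms: none
Why: Nucleophilic aromatic substitution (addition-elimination): the para formyl group stabilises the Meisenheimer adduct, so the phenoxide of 1 displaces fluoride, a routine way to 4-aryloxybenzaldehydes.

Step 2
Reactants: 3 4-(2-methoxyphenoxy)benzaldehyde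
Product: 4 4-(5-iodo-2-methoxyphenoxy)benzaldehyde
Conditions: NIS, TFA (0.3 equiv), MeCN, rt, dark
Reagents that add atoms: N-iodosuccinimide, O=C1CCC(=O)N1I
Why: Electrophilic aromatic iodination: ring A is switched off by its formyl group and in ring D the methoxy oxygen is a much stronger para director than the ether oxygen shared with the electron-poor ring A, so iodine should enter para to OMe, at the carbon that will carry the bridge.

Step 3
Reactants: 5 2-fluoro-3-methoxybenzaldehyde; 6 methyl 3-(3-hydroxyphenyl)propanoate
Product: 7 methyl 3-[3-(2-formyl-6-methoxyphenoxy)phenyl]propanoate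
Conditions: K2CO3, dry DMF, 110 °C
Reagents that add atoms: none
Why: Nucleophilic aromatic substitution: the ortho formyl group (helped by the inductive pull of the neighbouring OMe) activates the fluoride toward the phenoxide of 6, and dry carbonate base leaves the methyl ester and its alpha-hydrogens alone.

Step 4
Reactants: 7 methyl 3-[3-(2-formyl-6-methoxyphenoxy)phenyl]propanoate
Product: 8 methyl 3-{3-[2-(hydroxymethyl)-6-methoxyphenoxy]phenyl}propanoate
Conditions: NaBH4, MeOH/THF, 0 °C
Reagents that add atoms: none
Why: Chemoselective borohydride reduction: NaBH4 at 0 °C reduces the aryl aldehyde much faster than the aliphatic methyl ester.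

Step 5
Reactants: 8 methyl 3-{3-[2-(hydroxymethyl)-6-methoxyphenoxy]phenyl}propanoate
Product: 9 {3-methoxy-2-[3-(3-methoxy-3-oxopropyl)phenoxy]benzyl}triphenylphosphonium bromide
Conditions: PPh3·HBr, MeCN, reflux
Reagents that add atoms: triphenylphosphine hydrobromide, [Br-].c1ccc(cc1)[PH+](c1ccccc1)c1ccccc1
Why: Direct conversion of a benzylic alcohol into its phosphonium salt: HBr activates the benzylic position and PPh3 traps it by substitution, a standard shortcut that avoids a separate benzylic bromide.

Step 6
Reactants: 9 {3-methoxy-2-[3-(3-methoxy-3-oxopropyl)phenoxy]benzyl}triphenylphosphonium bromide; 4 4-(5-iodo-2-methoxyphenoxy)benzaldehyde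
Product: 11 methyl 3-{3-[2-(2-{4-(5-iodo-2-methoxyphenoxy)phenyl}ethenyl)-6-methoxyphenoxy]phenyl}propanoate (E/Z mixture), via phosphonium ylide 10 (not isolated)
Conditions: K2CO3, 18-crown-6 (cat.), CH2Cl2, reflux
Reagents that add atoms: none
Why: Wittig olefination with a semi-stabilised benzylic ylide under solid-liquid phase-transfer conditions, mild enough for the ester and the aryl iodide, and the E/Z outcome is of no consequence because the double bond is saturated next.

Step 7
Reactants: 11 stilbene ester (E/Z mixture)
Product: 12 methyl 3-{3-[2-(2-{4-(5-iodo-2-methoxyphenoxy)phenyl}ethyl)-6-methoxyphenoxy]phenyl}propanoate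
Conditions: TsNHNH2 (excess, in portions), NaOAc, DME/H2O, reflux
Reagents that add atoms: none
Why: Diimide reduction: HN=NH released from the sulfonyl hydrazide delivers two hydrogens to the C=C bond in a concerted six-centre transfer and, unlike hydrogenation over palladium, does not touch the carbon-iodine bond or the ester.

Step 8
Reactants: 12 bibenzyl methyl ester
Product: 14 3-{3-[2-(2-{4-(5-iodo-2-methoxyphenoxy)phenyl}ethyl)-6-methoxyphenoxy]phenyl}propanoic acid, via lithium carboxylate 13 (not isolated)
Conditions: LiOH·H2O, THF/MeOH/H2O, rt; then 1 M HCl
Reagents that add atoms: lithium hydroxide, [Li+].[OH-]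
Why: Ester saponification by acyl-oxygen cleavage followed by protonation of carboxylate 13 in the work-up, with nothing else in 12 being base-sensitive.

Step 9
Reactants: 14 seco acid
Product: 15 1,3-dioxoisoindolin-2-yl 3-{3-[2-(2-{4-(5-iodo-2-methoxyphenoxy)phenyl}ethyl)-6-methoxyphenoxy]phenyl}propanoate
Conditions: N-hydroxyphthalimide, DIC, DMAP (cat.), CH2Cl2, rt
Reagents that add atoms: N-hydroxyphthalimide, O=C1c2ccccc2C(=O)N1O
Why: Carbodiimide (Steglich-type) esterification turns the acid into the redox-active N-hydroxyphthalimide ester, a chromatographically stable radical precursor, and leaves the aryl iodide untouched.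

Step 10
Reactants: 15 seco iodide N-hydroxyphthalimide ester
Product: 17 marchantin C dimethyl ether, via nickelacycle 16 (not isolated)
Conditions: NiCl2·6H2O (30 mol%), 2,2'-bipyridine (30 mol%), AgNO3 (0.3 equiv), LiCl (0.1 M, electrolyte), NMP, undivided cell, Mg anode/RVC cathode, constant current, rt; 15 added by syringe pump (final ca. 2 mM)
Reagents that add atoms: none
Why: Proposed new method: low-valent nickel made at the silver-coated cathode should first insert into the ring D carbon-iodine bond, the arylnickel then takes up one electron and passes it to its own tethered phthalimide ester, which loses phthalimide anion and CO2 to leave the primary 2-(ring C)ethyl radical, and this radical is caught by the divalent arylnickel centre of the same molecule to give trivalent nickelacycle 16, whose reductive elimination forms the aryl-CH2 bond. The closest known reaction type is the intermolecular nickel-catalysed, zinc- or cathode-driven decarboxylative arylation of N-hydroxyphthalimide esters with aryl iodides, in which 3-arylpropanoic esters are standard partners, and what is new is its use to close a macrocycle. The only ring closed is the 18-membered cyclophane ring, formed by radical-to-metal recombination to a 19-membered metallacycle and ring contraction through reductive elimination, so no endo or exo attack on a pi system is involved. No stereocentre is created. The step needs intramolecular over intermolecular capture and cross-coupling over hydrodeiodination, hydrodecarboxylation and aryl-aryl homocoupling, which is served by slow addition into a dilute cell in which nickel always exceeds free substrate, by pairing a fast-inserting iodide with the harder-to-reduce unsubstituted phthalimide ester so that the aryl end is metalated before the radical is born, and by the ortho (ring B) and meta (rings C and D) ether hinges that fold the chain. The radical itself is forgiving, since no 1,5-hydrogen is within reach, its 1,2-aryl shift is degenerate, and bipyridine-ligated trivalent nickel should eliminate faster than it loses a beta-hydride or chain-walks, so the linear bridge is expected.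

Step 11
Reactants: 17 marchantin C dimethyl ether
Product: 19 marchantin C, via bis(dibromoboryl) ether 18 (not isolated)
Conditions: BBr3, CH2Cl2, −78 °C to rt; then H2O
Reagents that add atoms: none
Why: Lewis-acid aryl methyl ether cleavage: BBr3 binds each methoxy oxygen and bromide attacks the methyl carbon by SN2, whereas the two diaryl ether oxygens offer no sp3 carbon to attack, and water then hydrolyses boryl ether 18 to the free bisphenol.

**Compound list**

1 | guaiacol (2-methoxyphenol) | COc1ccccc1O | starting material
2 | 4-fluorobenzaldehyde | O=Cc1ccc(F)cc1 | starting material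
3 | 4-(2-methoxyphenoxy)benzaldehyde | COc1ccccc1Oc1ccc(C=O)cc1 | intermediate
4 | 4-(5-iodo-2-methoxyphenoxy)benzaldehyde | COc1ccc(I)cc1Oc1ccc(C=O)cc1 | intermediate
5 | 2-fluoro-3-methoxybenzaldehyde | COc1cccc(C=O)c1F | starting material
6 | methyl 3-(3-hydroxyphenyl)propanoate | COC(=O)CCc1cccc(O)c1 | starting material
7 | methyl 3-[3-(2-formyl-6-methoxyphenoxy)phenyl]propanoate | COC(=O)CCc1cccc(Oc2c(C=O)cccc2OC)c1 | intermediate
8 | methyl 3-{3-[2-(hydroxymethyl)-6-methoxyphenoxy]phenyl}propanoate | COC(=O)CCc1cccc(Oc2c(CO)cccc2OC)c1 | intermediate
9 | {3-methoxy-2-[3-(3-methoxy-3-oxopropyl)phenoxy]benzyl}triphenylphosphonium bromide | COC(=O)CCc1cccc(Oc2c(C[P+](c3ccccc3)(c3ccccc3)c3ccccc3)cccc2OC)c1.[Br-] | intermediate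
10 | benzylidene triphenylphosphorane (ylide) derived from 9 | COC(=O)CCc1cccc(Oc2c(C=P(c3ccccc3)(c3ccccc3)c3ccccc3)cccc2OC)c1 | intermediate
11 | methyl 3-{3-[2-(2-{4-(5-iodo-2-methoxyphenoxy)phenyl}ethenyl)-6-methoxyphenoxy]phenyl}propanoate, E/Z mixture | COC(=O)CCc1cccc(Oc2c(C=Cc3ccc(Oc4cc(I)ccc4OC)cc3)cccc2OC)c1 | intermediate
12 | methyl 3-{3-[2-(2-{4-(5-iodo-2-methoxyphenoxy)phenyl}ethyl)-6-methoxyphenoxy]phenyl}propanoate | COC(=O)CCc1cccc(Oc2c(CCc3ccc(Oc4cc(I)ccc4OC)cc3)cccc2OC)c1 | intermediate
13 | lithium salt of acid 14 | [Li+].[O-]C(=O)CCc1cccc(Oc2c(CCc3ccc(Oc4cc(I)ccc4OC)cc3)cccc2OC)c1 | intermediate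
14 | 3-{3-[2-(2-{4-(5-iodo-2-methoxyphenoxy)phenyl}ethyl)-6-methoxyphenoxy]phenyl}propanoic acid | OC(=O)CCc1cccc(Oc2c(CCc3ccc(Oc4cc(I)ccc4OC)cc3)cccc2OC)c1 | intermediate
15 | 1,3-dioxoisoindolin-2-yl ester of acid 14 | O=C(CCc1cccc(Oc2c(CCc3ccc(Oc4cc(I)ccc4OC)cc3)cccc2OC)c1)ON1C(=O)c2ccccc2C1=O | intermediate
16 | proposed 19-membered aryl(alkyl)iodo(2,2'-bipyridine)nickel metallacycle, trivalent nickel bridging ring D C-4 and the bridge CH2 | COc1ccc2cc1Oc1ccc(cc1)CCc1cccc(OC)c1Oc1cccc(c1)CC[Ni-2]23(I)[n+]4ccccc4-c4cccc[n+]43 | intermediate
17 | marchantin C dimethyl ether | COc1ccc2cc1Oc1ccc(cc1)CCc1cccc(OC)c1Oc1cccc(c1)CC2 | intermediate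
18 | bis(dibromoboryl) ether of marchantin C | BrB(Br)Oc1ccc2cc1Oc1ccc(cc1)CCc1cccc(OB(Br)Br)c1Oc1cccc(c1)CC2 | intermediate
19 | marchantin C | Oc1ccc2cc1Oc1ccc(cc1)CCc1cccc(O)c1Oc1cccc(c1)CC2 | target

**Step count**

Total steps: 11. Longest linear sequence: 9 steps (steps 3 to 11, from 5 and 6).

**Steps most likely to fail**

1. Step 10. The radical may be captured by a nickel centre on another molecule, which leads to oligomerisation. It may also abstract hydrogen from the solvent before capture, the carbon-iodine bond may be reduced without coupling, or two arylnickel centres may homocouple. The fallback replaces the one-electron closure with a two-electron one built from known chemistry, and it forms the same aryl-CH2 bond. It sets out from acid 14. Kochi oxidative decarboxylation (Pb(OAc)4, Cu(OAc)2 cat., pyridine, benzene, reflux) gives the terminal styrene 2-(3-ethenylphenoxy)-1-{2-[4-(5-iodo-2-methoxyphenoxy)phenyl]ethyl}-3-methoxybenzene F1. Anti-Markovnikov hydroboration with 9-BBN-H in THF gives the B-(2-arylethyl)-9-borabicyclo[3.3.1]nonane F2. This borane is not isolated. It is run slowly into PdCl2(dppf), AsPh3 and Cs2CO3 in DMF/THF/H2O at high dilution, an intramolecular B-alkyl Suzuki-Miyaura macrocyclisation. The sequence comes back to the route at 17.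

2. Step 3. Displacement may be sluggish, because the fluoride is flanked on both sides and activated by only one formyl group, and the methyl ester may be slowly lost at the temperature then needed. The fallback replaces addition-elimination with a copper-catalysed Ullmann-type C–O coupling. It sets out from phenol 6, which is coupled with purchased 2-bromo-3-methoxybenzaldehyde (CuI, N,N-dimethylglycine, Cs2CO3, dioxane, 90 °C), where the ortho formyl group assists the copper insertion. It comes back directly at 7 and makes no new compound (F0).

3. Step 2. Regiocontrol may be incomplete (attack para to the aryloxy oxygen), or a second iodination may occur. The fallback puts the halogen in before the ether bond, on a ring where OMe is the only effective director. It sets out from guaiacol 1. Acetylation (Ac2O, pyridine) gives 2-methoxyphenyl acetate F3. Iodination (NIS, TFA, MeCN) para to OMe gives 5-iodo-2-methoxyphenyl acetate F4. Methanolysis (K2CO3, MeOH, rt) gives 5-iodo-2-methoxyphenol F5. SNAr with 2 (K2CO3, DMF, 130 °C) then comes back to the route at 4.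

**Further compounds**

F1 | step 10 | 2-(3-ethenylphenoxy)-1-{2-[4-(5-iodo-2-methoxyphenoxy)phenyl]ethyl}-3-methoxybenzene | C=Cc1cccc(Oc2c(CCc3ccc(Oc4cc(I)ccc4OC)cc3)cccc2OC)c1
F2 | step 10 | B-(2-arylethyl)-9-borabicyclo[3.3.1]nonane from F1 | C1CC2CCCC(C1)B2CCc1cccc(Oc2c(CCc3ccc(Oc4cc(I)ccc4OC)cc3)cccc2OC)c1
F0 | step 3 | none | none
F3 | step 2 | 2-methoxyphenyl acetate | COc1ccccc1OC(C)=O
F4 | step 2 | 5-iodo-2-methoxyphenyl acetate | COc1ccc(I)cc1OC(C)=O
F5 | step 2 | 5-iodo-2-methoxyphenol | COc1ccc(I)cc1O
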